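**Retrosynthetic overview**

- The target is reached last by BBr3 cleavage of both methyl ethers of the bis(methyl ether) diarylmethane.
- Ring A (C1 bearing the CH2, C3 bearing Br, C4 bearing O) has its bromine ortho and its CH2 para to the oxygen. This pattern maps onto a 3-bromo-5-benzyl-2-pyrone that reacts with 1,1-dimethoxyethene in a [4+2] cycloaddition, forming ring A bonds C3–C4 and C5–C6, followed by loss of CO2 and methanol.
- The bromopyrone comes from bromodecarboxylation of the pyrone-3-carboxylic acid. The pyrone ring is built from the enamine of a 3-arylpropanal and dimethyl 2-(methoxymethylene)malonate.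
- The aldehyde comes from 3-(4-hydroxyphenyl)propanoic acid by ortho,ortho-dibromination, double methylation and half-reduction of the ester.
- Ring order: ring B is carried from the start, the pyrone ring is formed second, ring A last.

Key step: step 7

Remark: the target has no stereocentre. The bridged lactone 12 is racemic and its stereocentres are destroyed within the same step. Dimethyl 2-(methoxymethylene)malonate is taken as a purchasable reagent.

**Route**

Step 1
Reactants: 1 3-(4-hydroxyphenyl)propanoic acid
Product: 2 3-(3,5-dibromo-4-hydroxyphenyl)propanoic acid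
Conditions: Br2 (2.1 equiv), AcOH, rt
Reagents that add atoms: bromine, BrBr
Why: Electrophilic aromatic bromination; the free phenol directs both bromines to its two ortho positions because the para position carries the side chain.

Step 2
Reactants: 2 3-(3,5-dibromo-4-hydroxyphenyl)propanoic acid
Product: 3 methyl 3-(3,5-dibromo-4-methoxyphenyl)propanoate
Conditions: MeI (3 equiv), K2CO3 (2 equiv), DMF, 40 °C
Reagents that add atoms: iodomethane, CI
Why: Williamson ether synthesis and carboxylate O-alkylation in one operation (two SN2 methylations), the acidic 2,6-dibromophenol being fully ionised by K2CO3.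

Step 3
Reactants: 3 methyl 3-(3,5-dibromo-4-methoxyphenyl)propanoate
Product: 4 3-(3,5-dibromo-4-methoxyphenyl)propanal
Conditions: i-Bu2AlH (1.05 equiv), CH2Cl2, −78 °C; MeOH, then aq. potassium sodium tartrate
Reagents that add atoms: none
Why: Partial hydride reduction of a methyl ester, which should stop at the aluminium hemiacetal at −78 °C and release the aldehyde on work-up; aryl bromides and the aryl ether are inert.

Step 4
Reactants: 4 3-(3,5-dibromo-4-methoxyphenyl)propanal; 5 dimethyl 2-(methoxymethylene)malonate
Product: 8 methyl 5-(3,5-dibromo-4-methoxybenzyl)-2-oxo-2H-pyran-3-carboxylate, via morpholine enamine 6 (not isolated), via aminodiene diester 7 (not isolated)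
Conditions: morpholine (1.0 equiv), K2CO3, toluene, 0 °C to rt; 5 (1.2 equiv), 60 °C; then 2 M aq. HCl, THF, 50 °C
Reagents that add atoms: water, O
Why: Stork enamine addition–elimination at the alkoxymethylene carbon of 5 should give the push–pull aminodiene 7; aqueous acid hydrolyses its enamine terminus to the enol, which lactonises onto the cis ester (6-exo-trig, loss of methanol) to the 2-pyrone, the known annulation route to 3-carbomethoxy-2-pyrones.

Step 5
Reactants: 8 methyl 5-(3,5-dibromo-4-methoxybenzyl)-2-oxo-2H-pyran-3-carboxylate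
Product: 9 5-(3,5-dibromo-4-methoxybenzyl)-2-oxo-2H-pyran-3-carboxylic acid
Conditions: 6 M aq. HCl, AcOH, 90 °C
Reagents that add atoms: water, O
Why: Acid-catalysed ester hydrolysis; acid is chosen over hydroxide so that the pyrone lactone, which tolerates strong acid, is not opened by nucleophilic attack, and the aryl methyl ether is stable to HCl.

Step 6
Reactants: 9 5-(3,5-dibromo-4-methoxybenzyl)-2-oxo-2H-pyran-3-carboxylic acid
Product: 10 3-bromo-5-(3,5-dibromo-4-methoxybenzyl)-2H-pyran-2-one
Conditions: NBS (1.2 equiv), LiOAc (lithium acetate, 0.2 equiv), MeCN–H2O (9:1), rt, dark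
Reagents that add atoms: N-bromosuccinimide, O=C1CCC(=O)N1Br
Why: Hunsdiecker-type bromodecarboxylation of an α,β-unsaturated acid, as used on 2-pyrone carboxylic acids; Br+ attacks pyrone C3 ipso to the carboxylate (the nucleophilic end of the ring O–C6=C5–C4=C3 system) and the oxocarbenium-stabilised intermediate loses CO2.

Step 7
Reactants: 10 3-bromo-5-(3,5-dibromo-4-methoxybenzyl)-2H-pyran-2-one; 11 1,1-dimethoxyethene
Product: 14 1,3-dibromo-5-(3-bromo-4-methoxybenzyl)-2-methoxybenzene, via bridged bicyclic lactone 12 (not isolated), via dimethoxycyclohexadiene 13 (not isolated)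
Conditions: 11 (8 equiv), toluene, sealed tube, 130 °C
Reagents that add atoms: none
Why: The bromopyrone is the electron-poor 4π partner (pyrone C3=C4–C5=C6) and the ketene acetal the electron-rich 2π partner, so an inverse-electron-demand [4+2] cycloaddition joins the acetal CH2 to pyrone C6 and the acetal carbon to the bromine-bearing pyrone C3, giving bridged lactone 12. Retro-[4+2] extrusion of CO2 from 12 leaves cyclohexadiene 13, and thermal 1,2-elimination of methanol from its C(OMe)2–CH2 unit aromatises it to ring A of 14. The closest known reactions are the cycloadditions of 3-carbomethoxy-2-pyrones with 1,1-dimethoxyethene to give salicylate methyl ethers and of 3-bromo-2-pyrone with vinyl ethers. Ring A is closed by the intermolecular cycloaddition itself, which forms its C3–C4 and C5–C6 bonds; the two bridgehead stereocentres of 12 are transient and vanish on aromatisation, so no stereocontrol is needed. The selectivity required is regiochemical: the oxygenated carbon must end up beside C–Br, and this is secured by the polarisation of the pyrone, whose C6 is the electrophilic terminus of the doubly unsaturated lactone, matched with the nucleophilic CH2 terminus of the ketene acetal. Ring B, its two bromines and the CH2 link are spectators carried on pyrone C5.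

Step 8
Reactants: 14 1,3-dibromo-5-(3-bromo-4-methoxybenzyl)-2-methoxybenzene
Product: 15 2-bromo-4-(3,5-dibromo-4-hydroxybenzyl)phenol (target)
Conditions: BBr3 (5 equiv), CH2Cl2, −78 °C to rt; H2O
Reagents that add atoms: none
Why: Lewis-acid cleavage of aryl methyl ethers (bromide SN2 attack on the boron-coordinated O–CH3) should free both phenols; the aryl bromides and the diarylmethane CH2 are inert.

**Compound list**

1 | 3-(4-hydroxyphenyl)propanoic acid | OC(=O)CCc1ccc(O)cc1 | starting material
2 | 3-(3,5-dibromo-4-hydroxyphenyl)propanoic acid | OC(=O)CCc1cc(Br)c(O)c(Br)c1 | intermediate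
3 | methyl 3-(3,5-dibromo-4-methoxyphenyl)propanoate | COC(=O)CCc1cc(Br)c(OC)c(Br)c1 | intermediate
4 | 3-(3,5-dibromo-4-methoxyphenyl)propanal | O=CCCc1cc(Br)c(OC)c(Br)c1 | intermediate
5 | dimethyl 2-(methoxymethylene)malonate | COC=C(C(=O)OC)C(=O)OC | starting material
6 | (E)-4-[3-(3,5-dibromo-4-methoxyphenyl)prop-1-en-1-yl]morpholine | COc1c(Br)cc(C/C=C/N2CCOCC2)cc1Br | intermediate (not isolated)
7 | dimethyl 2-[(E)-2-(3,5-dibromo-4-methoxybenzyl)-3-(morpholin-4-yl)prop-2-en-1-ylidene]malonate | COC(=O)C(C(=O)OC)=C/C(Cc1cc(Br)c(OC)c(Br)c1)=C/N1CCOCC1 | intermediate (not isolated)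
8 | methyl 5-(3,5-dibromo-4-methoxybenzyl)-2-oxo-2H-pyran-3-carboxylate | COC(=O)c1cc(Cc2cc(Br)c(OC)c(Br)c2)coc1=O | intermediate
9 | 5-(3,5-dibromo-4-methoxybenzyl)-2-oxo-2H-pyran-3-carboxylic acid | OC(=O)c1cc(Cc2cc(Br)c(OC)c(Br)c2)coc1=O | intermediate
10 | 3-bromo-5-(3,5-dibromo-4-methoxybenzyl)-2H-pyran-2-one | O=c1occ(Cc2cc(Br)c(OC)c(Br)c2)cc1Br | intermediate
11 | 1,1-dimethoxyethene | C=C(OC)OC | starting material
12 | 4-bromo-6-(3,5-dibromo-4-methoxybenzyl)-8,8-dimethoxy-2-oxabicyclo[2.2.2]oct-5-en-3-one (racemic, one enantiomer drawn; the two bridgeheads are fixed relative to each other by the bicycle) | O=C1O[C@H]2CC(OC)(OC)[C@]1(Br)C=C2Cc1cc(Br)c(OC)c(Br)c1 | intermediate (not isolated)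
13 | 1-bromo-3-(3,5-dibromo-4-methoxybenzyl)-6,6-dimethoxycyclohexa-1,3-diene | COC1(OC)CC=C(Cc2cc(Br)c(OC)c(Br)c2)C=C1Br | intermediate (not isolated)
14 | 1,3-dibromo-5-(3-bromo-4-methoxybenzyl)-2-methoxybenzene | COc1ccc(Cc2cc(Br)c(OC)c(Br)c2)cc1Br | intermediate
15 | 2-bromo-4-(3,5-dibromo-4-hydroxybenzyl)phenol | Oc1ccc(Cc2cc(Br)c(O)c(Br)c2)cc1Br | target

**Summary**

Total step count: 8. Longest linear sequence: 8 steps (from 1; compounds 5 and 11 are purchased).

Steps most likely to fail:

1. Step 7. The C5 alkyl group makes the bromopyrone a weaker electron-poor diene than an ester-bearing pyrone, so the cycloaddition may be slow and lose out to oligomerisation of the ketene acetal, or the loss of CO2 and methanol may stall. Fallback, setting out from 8 and returning at 14: the cycloaddition is run on the more electron-poor pyrone ester and the bromine is put in afterwards. Compound 8 and 11 in toluene at 120 °C should give, through methyl 6-(3,5-dibromo-4-methoxybenzyl)-8,8-dimethoxy-3-oxo-2-oxabicyclo[2.2.2]oct-5-ene-4-carboxylate F1 and methyl 3-(3,5-dibromo-4-methoxybenzyl)-6,6-dimethoxycyclohexa-1,3-diene-1-carboxylate F2, the anisate methyl 5-(3,5-dibromo-4-methoxybenzyl)-2-methoxybenzoate F3. Saponification (LiOH, THF–H2O) should give 5-(3,5-dibromo-4-methoxybenzyl)-2-methoxybenzoic acid F4. Metal-free decarboxylative ipso-bromination of this ortho-methoxybenzoic acid (Bu4NBr3, K3PO4, MeCN, 100 °C) should then deliver 14.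

2. Step 6. Electrophilic bromine may instead add across the C5–C6 enol-ether bond of the pyrone and, in the aqueous medium, lead to ring opening, or the ipso intermediate may fail to lose CO2. Fallback, setting out from 9 and returning at 10: the carboxyl group is removed first and the bromine is introduced by addition–elimination. Protodecarboxylation of 9 (Ag2CO3 catalyst, AcOH, DMSO, 120 °C) should give 5-(3,5-dibromo-4-methoxybenzyl)-2H-pyran-2-one F5. Br2 in CH2Cl2 at 0 °C should add across C3 and C6 to give 3,6-dibromo-5-(3,5-dibromo-4-methoxybenzyl)-3,6-dihydro-2H-pyran-2-one F6 (mixture of diastereomers), and Et3N should eliminate HBr (H from C3, bromide from C6) to give 10.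

3. Step 4. The unbranched aldehyde may self-condense while the enamine forms, and free morpholine may attack reagent 5 at nitrogen instead of the enamine attacking at carbon. Fallback, setting out from 4 and returning at 8: the three-carbon unit is made as a vinylogous formamide and condensed with dimethyl malonate. Acetalisation of 4 (HC(OMe)3, MeOH, TsOH catalyst) should give 1,3-dibromo-5-(3,3-dimethoxypropyl)-2-methoxybenzene F7. Vilsmeier formylation of the acetal (POCl3, DMF, 70 °C; aq. K2CO3) should give (E)-2-(3,5-dibromo-4-methoxybenzyl)-3-(dimethylamino)acrylaldehyde F8. Knoevenagel condensation with dimethyl malonate (piperidine, AcOH, toluene, reflux) should give dimethyl 2-[(E)-2-(3,5-dibromo-4-methoxybenzyl)-3-(dimethylamino)prop-2-en-1-ylidene]malonate F9, which on warming with 2 M aq. HCl in THF should close to 8.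

**Further compounds**

F1 | step 7 | methyl 6-(3,5-dibromo-4-methoxybenzyl)-8,8-dimethoxy-3-oxo-2-oxabicyclo[2.2.2]oct-5-ene-4-carboxylate (racemic, one enantiomer drawn) | O=C1O[C@H]2CC(OC)(OC)[C@]1(C(=O)OC)C=C2Cc1cc(Br)c(OC)c(Br)c1
F2 | step 7 | methyl 3-(3,5-dibromo-4-methoxybenzyl)-6,6-dimethoxycyclohexa-1,3-diene-1-carboxylate | COC(=O)C1=CC(Cc2cc(Br)c(OC)c(Br)c2)=CCC1(OC)OC
F3 | step 7 | methyl 5-(3,5-dibromo-4-methoxybenzyl)-2-methoxybenzoate | COC(=O)c1cc(Cc2cc(Br)c(OC)c(Br)c2)ccc1OC
F4 | step 7 | 5-(3,5-dibromo-4-methoxybenzyl)-2-methoxybenzoic acid | OC(=O)c1cc(Cc2cc(Br)c(OC)c(Br)c2)ccc1OC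
F5 | step 6 | 5-(3,5-dibromo-4-methoxybenzyl)-2H-pyran-2-one | O=c1ccc(Cc2cc(Br)c(OC)c(Br)c2)co1
F6 | step 6 | 3,6-dibromo-5-(3,5-dibromo-4-methoxybenzyl)-3,6-dihydro-2H-pyran-2-one (mixture of diastereomers, configuration not defined) | O=C1OC(Br)C(Cc2cc(Br)c(OC)c(Br)c2)=CC1Br
F7 | step 4 | 1,3-dibromo-5-(3,3-dimethoxypropyl)-2-methoxybenzene | COC(CCc1cc(Br)c(OC)c(Br)c1)OC
F8 | step 4 | (E)-2-(3,5-dibromo-4-methoxybenzyl)-3-(dimethylamino)acrylaldehyde | CN(C)/C=C(\Cc1cc(Br)c(OC)c(Br)c1)C=O
F9 | step 4 | dimethyl 2-[(E)-2-(3,5-dibromo-4-methoxybenzyl)-3-(dimethylamino)prop-2-en-1-ylidene]malonate | COC(=O)C(C(=O)OC)=C/C(Cc1cc(Br)c(OC)c(Br)c1)=C/N(C)C
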